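**Retrosynthetic overview**
- Endgame: the C2 and C13 acetates come from silyl ethers and the C8 tiglate from a free carbinol; the C8–OH, the cyclopentane C6–C10 and the whole butenolide come from one carboxylative cascade on allene 12 with CO2 (new bonds O–C6, C11–C12 and C7–C8).
- Enabling feature: the lactone γ-carbon C6 is a quaternary cyclobutane carbon whose only non-cyclobutane carbon neighbour is the β-carbon C7. The unit C6–C7=C11 is therefore a masked cyclobutylidene allene: its sp2 C11–H can be lithiated and carboxylated, its terminus C6 accepts the carboxylate oxygen, and its central carbon C7 lies five atoms from a CH2CHO arm held on the endo face at C10.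
- The allene comes from the C6 cyclobutanone by acetylide addition and anti-SN2′ Pd-hydride delivery, which turns the C6 carbinol centre into a defined allene axis.
- The C10 quaternary centre comes from a dichlorocyclobutanone (cuprate reductive alkylation, methyl from the exo face); the cyclobutane comes from a dichloroketene [2+2] on a cyclopentene.
- Ring order: cyclopentane C1–C5 (chiral pool enone plus MeLi), then the cyclobutane, then butenolide and cyclopentane C6–C10 together in the key step.

Key step: step 8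

Remark: locants follow the sesquiterpene-lactone convention (C12 lactone C=O, C11 α-carbon, C13 CH2O, C7 β-carbon, C6 O-bearing cyclobutane carbon, C8 CH–O-tiglate, C9 CH2, C10 C–CH3, C1/C5 cyclobutane CH, C2 CH–OAc, C3 CH2, C4 C(CH3)OH); exo/endo mean anti/syn to the cyclopentane C1–C5 across the cyclobutane. The target is cis-syn-cis, so the ring C6–C10 must be closed on the endo face.

**Step 1**
Reactants: 1 (S)-4-(tert-butyldimethylsilyloxy)cyclopent-2-en-1-one
Product: 2 (1R,4S)-4-(tert-butyldimethylsilyloxy)-1-methylcyclopent-2-en-1-ol (OH cis to OTBS)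
Conditions: MeLi, Et2O, −78 °C; then H2O
Reagents that add atoms: methyllithium, [Li]C
Why: 1,2-addition of MeLi to the enone carbonyl anti to the silyloxy group should set the C4 tertiary carbinol with OH cis to the C2 oxygen (substrate-controlled carbonyl addition).

**Step 2**
Reactants: 2 the tertiary allylic alcohol
Product: 3 (1S,4R)-1-(tert-butyldimethylsilyloxy)-4-methyl-4-(triethylsilyloxy)cyclopent-2-ene
Conditions: TESOTf, 2,6-lutidine, CH2Cl2, −78 → 0 °C
Reagents that add atoms: triethylsilyl trifluoromethanesulfonate, CC[Si](CC)(CC)OS(=O)(=O)C(F)(F)F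
Why: silylation of the tertiary alcohol with a silyl triflate protects it for the ketene, cuprate and organolithium steps and puts two bulky groups on one alkene face.

**Step 3**
Reactants: 3 the cis-bis(silyl ether) cyclopentene
Product: 4 7,7-dichloro-2-exo-(tert-butyldimethylsilyloxy)-4-endo-methyl-4-exo-(triethylsilyloxy)-cis-bicyclo[3.2.0]heptan-6-one (target C6 = C=O and C10 = CCl2)
Conditions: Cl3CCOCl (slow addition), Zn–Cu, Et2O–DME, 0 → 23 °C
Reagents that add atoms: trichloroacetyl chloride (source of dichloroketene), O=C(Cl)C(Cl)(Cl)Cl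
Why: thermal ketene–alkene [2+2] cycloaddition should occur on the face anti to both silyloxy groups (setting C1 and C5 cis, both oxygens exo, C4 methyl endo), with the bulky CCl2 end bonding to C1 away from the quaternary C4 and the small C=O carbon to C5.

**Step 4**
Reactants: 4 the dichlorocyclobutanone
Product: 6 7-endo-allyl-7-exo-methyl-2-exo-(tert-butyldimethylsilyloxy)-4-endo-methyl-4-exo-(triethylsilyloxy)-cis-bicyclo[3.2.0]heptan-6-one, via lithium enolate 5 (not isolated)
Conditions: (CH2=CHCH2)2CuLi (pre-formed from allyllithium and CuI), THF, −78 °C; then MeI, HMPA, −78 → 0 °C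
Reagents that add atoms: lithium diallylcuprate, [Li+].C=CC[Cu-]CC=C; iodomethane, CI
Why: reductive alkylation of an α,α-dichloro ketone with a lithium dialkylcuprate (Cl/Cu exchange, then allyl transfer to the chloro enolate) gives the regiodefined C10 enolate, which MeI should alkylate from the convex exo face, so that C10 carries methyl exo and the allyl arm endo.

**Step 5**
Reactants: 6 the allyl methyl cyclobutanone
Product: 8 7-endo-(2,2-dimethoxyethyl)-7-exo-methyl-2-exo-(tert-butyldimethylsilyloxy)-4-endo-methyl-4-exo-(triethylsilyloxy)-cis-bicyclo[3.2.0]heptan-6-one, via keto aldehyde 7 (not isolated)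
Conditions: O3, CH2Cl2–MeOH, −78 °C; Me2S; then HC(OMe)3, CeCl3·7H2O (cat.), MeOH, 23 °C
Reagents that add atoms: ozone, [O-][O+]=O; trimethyl orthoformate, COC(OC)OC
Why: ozonolysis of the terminal alkene gives the C8 aldehyde, and CeCl3-catalysed acetalisation should take the aldehyde selectively over the hindered α-quaternary cyclobutanone.

**Step 6**
Reactants: 8 the keto acetal; 9 tert-butyl(diphenyl)(prop-2-yn-1-yloxy)silane
Product: 11 methyl carbonate of the 6-endo-hydroxy-6-exo-[3-(tert-butyldiphenylsilyloxy)prop-1-ynyl] derivative of 8, via lithium alkoxide 10 (not isolated)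
Conditions: 9, n-BuLi, THF, −78 °C; add 8, −78 °C; then ClCO2Me, −78 → 0 °C
Reagents that add atoms: methyl chloroformate, COC(=O)Cl
Why: acetylide 1,2-addition to the strained cyclobutanone should come from the convex exo face (alkyne exo, oxygen endo), and the tertiary alkoxide is trapped in situ as the propargylic carbonate (O-acylation).

**Step 7**
Reactants: 11 the tertiary propargylic carbonate
Product: 12 6-[3-(tert-butyldiphenylsilyloxy)prop-1-enylidene]-7-endo-(2,2-dimethoxyethyl)-7-exo-methyl-2-exo-(tert-butyldimethylsilyloxy)-4-endo-methyl-4-exo-(triethylsilyloxy)-cis-bicyclo[3.2.0]heptane (allene C6=C7=C11, allenic H on the exo face)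
Conditions: Pd2(dba)3·CHCl3 (2.5 mol %), n-Bu3P (10 mol %), HCO2NH4, THF, 40 °C
Reagents that add atoms: none
Why: Pd-catalysed formate hydrogenolysis of a propargylic carbonate: anti-SN2′ oxidative addition gives the σ-allenyl palladium (favoured by the tertiary C6), formate decarboxylates to Pd–H and reductive elimination with retention should place H on C11 on the exo face (centre-to-axis chirality transfer).

**Step 8**
Reactants: 12 the vinylidenecyclobutane acetal
Product: 16 tetracyclic 8-hydroxy butenolide (2-O-TBS, 4-O-TES, 13-O-TBDPS; C6–O exo, C8–OH on the convex face), via allenyllithium 13 (not isolated), via lithium allenoate 14 (not isolated), via allenoic acid aldehyde 15 (not isolated)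
Conditions: n-BuLi (1.1 equiv), THF, −78 °C; CO2 (1 atm), −78 → 0 °C; then 1,4-dioxane, AcOH, H2O, Pd(OAc)2 (10 mol %), 2,2′-bipyridine (12 mol %), 60 °C
Reagents that add atoms: carbon dioxide, O=C=O; water, O
Why: Proposed new method: deprotonation of the exo allenic C11–H gives 1-lithioallene 13, which CO2 should capture at C11 with retention of the allene axis (C11–C12 bond; γ-attack is blocked because C6 is a fully substituted cyclobutane carbon), so the carboxylate of 14 sits on the exo face, and AcOH/H2O then frees the acid and hydrolyses the acetal to aldehyde 15. Pd(II) binds the C6=C7 π-bond on the endo face, where the C8 aldehyde can chelate it, the carboxylate oxygen adds anti from the exo face (5-endo-trig oxypalladation, O–C6 bond), and the resulting butenolid-3-yl palladium at C7 adds across the tethered aldehyde (5-exo-trig 1,2-insertion, C7–C8 bond) before AcOH protonolysis of the Pd alkoxide returns Pd(II). The closest known reaction types are the CO2 carboxylation of 1-lithioallenes to 2,3-allenoic acids, the Pd(II)-catalysed lactonisation–coupling of 2,3-allenoic acids through butenolidyl palladium species, and the Pd(OAc)2/bipyridine nucleopalladation–aldehyde addition of alkynals; their merger in one flask on an allene is the untested part. C6 is set by axis-to-centre chirality transfer (carboxylate exo, hence O exo and C7 endo) and is matched by the tether, because the C9–C8 arm on the endo face of C10 can only reach C7 in a cis-fused cyclopentane. C8 should form with the Pd-bound oxygen on the convex face of the new ring and H towards the concave pocket of the cis-syn-cis skeleton. The step needs α-carboxylation, a configurationally stable allenyllithium and carbonyl insertion faster than protodepalladation; the quaternary γ-carbon, the −78 °C lithiation, and the bipyridine ligand together with a chelating aldehyde five atoms away are meant to secure these.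

**Step 9**
Reactants: 16 the 8-hydroxy butenolide
Product: 17 8-O-tiglate of 16
Conditions: tiglic acid, DCC, DMAP, CH2Cl2, 23 °C
Reagents that add atoms: tiglic acid, C/C=C(\C)C(=O)O
Why: Steglich esterification of the only free hydroxyl with the (E)-configured acid installs the tiglate without touching the silyl ethers.

**Step 10**
Reactants: 17 the tris(silyl ether) tiglate
Product: 18 2,4,13-triol 8-tiglate
Conditions: HF·pyridine, pyridine, THF, 0 → 23 °C
Reagents that add atoms: none
Why: buffered acidic fluoride should cleave the primary TBDPS, secondary TBS and tertiary TES ethers while the butenolide and tiglate survive and base-mediated acyl migration from O8 to O13 is avoided.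

**Step 11**
Reactants: 18 the triol
Product: 19 CNP0210373.1
Conditions: Ac2O, pyridine, DMAP (cat.), CH2Cl2, 0 °C
Reagents that add atoms: acetic anhydride, CC(=O)OC(C)=O
Why: acetylation should take the primary C13 and secondary C2 hydroxyls and leave the hindered tertiary C4–OH free (chemoselective O-acylation).

**Compound list**
1 | (S)-4-(tert-butyldimethylsilyloxy)cyclopent-2-en-1-one | O=C1C=C[C@@H](O[Si](C)(C)C(C)(C)C)C1 | starting material
2 | (1R,4S)-4-(tert-butyldimethylsilyloxy)-1-methylcyclopent-2-en-1-ol | C1[C@@H](O[Si](C)(C)C(C)(C)C)C[C@@](C)(O)C=1 | intermediate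
3 | (1S,4R)-1-(tert-butyldimethylsilyloxy)-4-methyl-4-(triethylsilyloxy)cyclopent-2-ene | C1[C@@H](O[Si](C)(C)C(C)(C)C)C[C@@](C)(O[Si](CC)(CC)CC)C=1 | intermediate
4 | 7,7-dichlorobicyclo[3.2.0]heptan-6-one (2-exo-OTBS, 4-endo-Me, 4-exo-OTES) | ClC1(Cl)[C@@H]2[C@@H](O[Si](C)(C)C(C)(C)C)C[C@@](C)(O[Si](CC)(CC)CC)[C@@H]2C1=O | intermediate
5 | lithium enolate of the 7-allyl cyclobutanone (not isolated) | C=CCC1[C@@H]2[C@@H](O[Si](C)(C)C(C)(C)C)C[C@@](C)(O[Si](CC)(CC)CC)[C@@H]2C=1[O-].[Li+] | intermediate
6 | 7-endo-allyl-7-exo-methyl cyclobutanone | C=CC[C@]1(C)[C@@H]2[C@@H](O[Si](C)(C)C(C)(C)C)C[C@@](C)(O[Si](CC)(CC)CC)[C@@H]2C1=O | intermediate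
7 | keto aldehyde (7-endo-CH2CHO; not isolated) | O=CC[C@]1(C)[C@@H]2[C@@H](O[Si](C)(C)C(C)(C)C)C[C@@](C)(O[Si](CC)(CC)CC)[C@@H]2C1=O | intermediate
8 | keto dimethyl acetal (7-endo-CH2CH(OMe)2) | COC(OC)C[C@]1(C)[C@@H]2[C@@H](O[Si](C)(C)C(C)(C)C)C[C@@](C)(O[Si](CC)(CC)CC)[C@@H]2C1=O | intermediate
9 | tert-butyl(diphenyl)(prop-2-yn-1-yloxy)silane | C#CCO[Si](c1ccccc1)(c1ccccc1)C(C)(C)C | starting material
10 | lithium tertiary propargylic alkoxide (alkyne exo, O endo; not isolated) | COC(OC)C[C@]1(C)[C@@H]2[C@@H](O[Si](C)(C)C(C)(C)C)C[C@@](C)(O[Si](CC)(CC)CC)[C@@H]2[C@]1(C#CCO[Si](c1ccccc1)(c1ccccc1)C(C)(C)C)[O-].[Li+] | intermediate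
11 | tertiary propargylic methyl carbonate | COC(OC)C[C@]1(C)[C@@H]2[C@@H](O[Si](C)(C)C(C)(C)C)C[C@@](C)(O[Si](CC)(CC)CC)[C@@H]2[C@]1(C#CCO[Si](c1ccccc1)(c1ccccc1)C(C)(C)C)OC(=O)OC | intermediate
12 | vinylidenecyclobutane acetal (allene C6=C7=C11, H exo) | COC(OC)C[C@]1(C)[C@@H]2[C@@H](O[Si](C)(C)C(C)(C)C)C[C@@](C)(O[Si](CC)(CC)CC)[C@@H]2C1=[C@]=C([H])CO[Si](c1ccccc1)(c1ccccc1)C(C)(C)C | intermediate
13 | 1-lithioallene (Li on C11, exo; not isolated) | COC(OC)C[C@]1(C)[C@@H]2[C@@H](O[Si](C)(C)C(C)(C)C)C[C@@](C)(O[Si](CC)(CC)CC)[C@@H]2C1=[C@]=C([Li])CO[Si](c1ccccc1)(c1ccccc1)C(C)(C)C | intermediate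
14 | lithium 2,3-allenoate acetal (not isolated) | COC(OC)C[C@]1(C)[C@@H]2[C@@H](O[Si](C)(C)C(C)(C)C)C[C@@](C)(O[Si](CC)(CC)CC)[C@@H]2C1=[C@]=C(C(=O)[O-])CO[Si](c1ccccc1)(c1ccccc1)C(C)(C)C.[Li+] | intermediate
15 | 2,3-allenoic acid aldehyde (not isolated) | O=CC[C@]1(C)[C@@H]2[C@@H](O[Si](C)(C)C(C)(C)C)C[C@@](C)(O[Si](CC)(CC)CC)[C@@H]2C1=[C@]=C(C(=O)O)CO[Si](c1ccccc1)(c1ccccc1)C(C)(C)C | intermediate
16 | tetracyclic 8-hydroxy butenolide (2-O-TBS, 4-O-TES, 13-O-TBDPS) | O[C@H]1C[C@]2(C)[C@@H]3[C@@H](O[Si](C)(C)C(C)(C)C)C[C@@](C)(O[Si](CC)(CC)CC)[C@@H]3[C@@]23OC(=O)C(CO[Si](c4ccccc4)(c4ccccc4)C(C)(C)C)=C13 | intermediate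
17 | 8-O-tiglate tris(silyl ether) | C/C=C(\C)C(=O)O[C@H]1C[C@]2(C)[C@@H]3[C@@H](O[Si](C)(C)C(C)(C)C)C[C@@](C)(O[Si](CC)(CC)CC)[C@@H]3[C@@]23OC(=O)C(CO[Si](c4ccccc4)(c4ccccc4)C(C)(C)C)=C13 | intermediate
18 | 2,4,13-triol 8-tiglate | C/C=C(\C)C(=O)O[C@H]1C[C@]2(C)[C@@H]3[C@@H](O)C[C@@](C)(O)[C@@H]3[C@@]23OC(=O)C(CO)=C13 | intermediate
19 | CNP0210373.1 | C/C=C(\C)C(=O)O[C@H]1C[C@]2(C)[C@@H]3[C@@H](OC(C)=O)C[C@@](C)(O)[C@@H]3[C@@]23OC(=O)C(COC(C)=O)=C13 | target

**Step count and risks**
Total step count: 11. Longest linear sequence: 11 steps (from 1).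

Steps most likely to fail:

1. Step 8. The butenolidyl palladium may be protonated before it inserts the aldehyde, or acid alone may cycloisomerise the allenoic acid, so that the lactone forms without the C7–C8 bond. The fallback uses known chemistry and sets out from 12. Lithiation and CO2 capture as before, but the lithium allenoate is quenched in the same flask with I2 (iodolactonisation of a 2,3-allenoate, still making O–C6 and C11–C12 in one operation), which should give the β-iodobutenolide dimethyl acetal F1. PPTS in wet acetone would then free the iodo aldehyde F2, and an intramolecular Nozaki–Hiyama–Kishi reaction (CrCl2, cat. NiCl2, DMF) would close C7–C8 and return to 16.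

2. Step 3. The alkene is deactivated by two allylic C–O bonds, so ketene oligomerisation may outrun cycloaddition, and ZnCl2 may ionise the tertiary allylic silyl ether. The fallback sets out from 3. A keteniminium [2+2] cycloaddition (N,N-dimethylpent-4-enamide, Tf2O, 2,4,6-collidine, ClCH2CH2Cl, reflux) uses a far more electrophilic, amine-buffered partner that already carries the allyl arm and would give the cyclobutaniminium triflate F3. Aqueous NaHCO3 hydrolysis gives the 7-allyl cyclobutanone F4 (C10 epimers), and LDA then MeI (exo attack) returns to 6.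

3. Step 4. The chloro enolate may be protonated or over-reduced without carbon transfer, and allyl groups may be lost from copper by coupling. The fallback sets out from 4. Zn–Cu, NH4Cl, MeOH gives the parent cyclobutanone F5; LDA then allyl bromide (−78 °C) gives the exo-allyl ketone F6; a second enolisation toward C10 (LDA) and MeI from the exo face returns to 6 with the same C10 configuration.

Further compounds
F1 | step 8 | β-iodobutenolide dimethyl acetal (C7–I, C6–O exo) | COC(OC)C[C@]1(C)[C@@H]2[C@@H](O[Si](C)(C)C(C)(C)C)C[C@@](C)(O[Si](CC)(CC)CC)[C@@H]2[C@@]13OC(=O)C(CO[Si](c4ccccc4)(c4ccccc4)C(C)(C)C)=C3I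
F2 | step 8 | β-iodobutenolide aldehyde | O=CC[C@]1(C)[C@@H]2[C@@H](O[Si](C)(C)C(C)(C)C)C[C@@](C)(O[Si](CC)(CC)CC)[C@@H]2[C@@]13OC(=O)C(CO[Si](c4ccccc4)(c4ccccc4)C(C)(C)C)=C3I
F3 | step 3 | 7-allyl cyclobutaniminium triflate | C=CCC1[C@@H]2[C@@H](O[Si](C)(C)C(C)(C)C)C[C@@](C)(O[Si](CC)(CC)CC)[C@@H]2C1=[N+](C)C.[O-]S(=O)(=O)C(F)(F)F
F4 | step 3 | 7-allyl cyclobutanone (C10 epimers) | C=CCC1[C@@H]2[C@@H](O[Si](C)(C)C(C)(C)C)C[C@@](C)(O[Si](CC)(CC)CC)[C@@H]2C1=O
F5 | step 4 | parent cyclobutanone (C10 = CH2) | C1[C@@H]2[C@@H](O[Si](C)(C)C(C)(C)C)C[C@@](C)(O[Si](CC)(CC)CC)[C@@H]2C1=O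
F6 | step 4 | 7-exo-allyl cyclobutanone | C=CC[C@H]1[C@@H]2[C@@H](O[Si](C)(C)C(C)(C)C)C[C@@](C)(O[Si](CC)(CC)CC)[C@@H]2C1=O
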